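## Structural features

The target joins a 7-methoxy-2,2-dimethyl-2H-chromene to a 5-acetyl-6-hydroxy-1-benzofuran. Chromene C6 and benzofuran C2 are bridged by the chain C(OH)(CH3)–CH2–CH(CH3): the tertiary carbinol is benzylic to the chromene arene, and the methine is bonded directly to furan C2. The two stereocentres, (S) at the carbinol and (S) at the methine, are separated by a CH2 (1,3-relationship), so neither can be relied on to control the other. The carbinol lies ortho to the methoxy group and para to the pyran oxygen, so it ionises or dehydrates with traces of acid. The chromene C3=C4 bond is an electron-rich styrene, sensitive to acid, electrophiles and hydrogenation. The ortho-hydroxyacetophenone unit adds an acidic phenol and an electrophilic ketone. The real difficulty is the acyclic 1,3-stereodyad containing a fully substituted carbinol, which must be built and unmasked without acid. The key step exploits the methine carbon with its CH3, its CH2 neighbour and its bond to benzofuran C2: this is a 2-methyl-1-functionalised alkyl unit, the product of methyl–metal addition across a terminal alkene, and the metal-bearing carbon later becomes benzofuran C2.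

## Logic of the disconnections

18 ⇒ 17. The O–Si bond at the carbinol is cut last. The tertiary benzylic hydroxyl is the most acid-labile function, so it stays masked until a basic fluoride step; the forward step must avoid acid completely.

17 ⇒ 13 + 15. The benzofuran bonds C3–C3a and O1–C2 are cut. This separates the chiral, chain-bearing chromene half from an aromatic half that already carries acetyl and hydroxyl. The forward step must couple a terminal alkyne with an ortho-iodophenol, tolerate a free phenol and a ketone, close the ring through the hydroxyl next to iodine, and not disturb the propargylic stereocentre.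

15 ⇒ 14. The C–I bond is cut. The forward iodination must go to C5, not to C3 between the two hydroxyls.

13 ⇒ 12 ⇒ 11. The terminal alkyne carbon is removed and the oxidation level lowered, so the future benzofuran C2 becomes the CH2OH carbon of a 2-methylalkan-1-ol. The forward oxidation and one-carbon homologation must not epimerise the methyl-bearing α-carbon.

11 ⇒ 9. The C–CH3 bond at the methine and the C–O bond at the terminal carbon are cut. This removes one stereocentre and leaves a plain terminal alkene. The forward step must add methyl and metal to one alkene face, ignore the chromene alkene, and leave the benzylic C–O bond intact.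

9 ⇒ 8 ⇒ 6 + 7. The O–Si bond and then the carbinol–CH2 bond are cut. The homoallylic tertiary alcohol is the allylation product of an aryl methyl ketone, which removes the second stereocentre. The forward step must deliver allyl to the Si face of a hindered, electron-rich ketone.

6 ⇒ 4 ⇒ 1 + 2. The pyran C4–C4a bond is cut (with reorganisation of the O1–C2 bond), then the aryl O–C bond. The dimethylpyran ring is traced to a catalogue phenol that already holds the acetyl and methoxy groups, and to a propargylic alcohol. The forward rearrangement must reach the ring carbon para to the methoxy group.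

## Other disconnections considered

Alternative 1: The cut is the benzofuran C2=C3 bond, with O1–C2 already present as an aryl ester. In the forward step the phosphonium salt A2 is deprotonated by a tertiary amine in hot toluene; the benzylic ylide attacks its own ester carbonyl and oxaphosphetane collapse gives A1, which has the same structure as 17.
- In its favour: the furan ring closes without transition metals, the chain position on C2 is unambiguous, and the acyl part could come from oxidation of 12 to the acid, so no alkyne is needed.
- Against it: the methine would sit α to an aryl ester and be exposed to amine base at 80–110 °C. That position is far more acidic than the propargylic carbon of the chosen route, so epimerisation or ketene formation is a real risk. The free phenol consumes base. The phosphonium part of A2 needs C-functionalisation of 14 at C5 (the same regiochemical question as iodination) plus a selective O-acylation.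
- Structure: equal; both plans need the same chiral chain, so the carboalumination question is untouched.
- Mechanism: the alternative is the better on metal residues and avoids a diazo reagent; it is the worse on configurational safety of the methine.
- Step economy: about three steps from 12 plus two to three for the aryl partner, against two plus one in the chosen plan.

Alternative 2: The cut is the bond between the carbinol carbon and the chain CH2. In the forward step the carbamate A4 is deprotonated by s-BuLi at −78 °C and borylated by the primary boronic ester A5; 1,2-shift of the alkyl group from boron to carbon with loss of the carbamate, then oxidation, gives A3.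
- In its favour: it is the most convergent plan, with two halves of similar size meeting as the quaternary carbinol forms.
- Equal or better: the carbinol configuration is relayed stereospecifically from a secondary benzylic alcohol made by ketone reduction, probably more dependable than enantioselective allylation of 6. The free tertiary alcohol emerges directly. The methine of A5 could be set by a copper-catalysed enantioselective hydroboration and never passes through an epimerisable aldehyde.
- Against it: s-BuLi forces a dioxolane on the ketone and a silyl ether on the phenol. The dioxolane must finally be hydrolysed with aqueous acid in the presence of the tertiary benzylic alcohol and the chromene, the two most acid-sensitive parts. Ring lithiation at chromene C8 (between two oxygens) can compete. The electron-rich aryl group lowers the configurational stability of the lithiated carbamate and makes borylation reversible.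
- Structure: the alternative is the better on convergence.
- Mechanism: stereospecific relay against catalyst control; the chosen plan is the better on the final deprotection.
- Step economy: a shorter longest linear sequence (a point for the alternative), but a similar or higher total because of two protections and two deprotections.

Alternative 3: The cut is the bond between benzofuran C2 and the methine. In the forward step the protected benzofuran A7 is lithiated at C2 and added to the secondary boronic ester A8; NBS brominates C3, the alkyl group migrates from boron to C2 with retention, and loss of boron and bromide restores the furan to give A6.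
- In its favour: convergent; the benzofuran nucleus is built separately; the coupling is stereospecific.
- Equal or better: the methine is never α to a carbonyl, which is better than the aldehyde stage of the chosen plan. The carbinol would be made exactly as in the chosen plan, which is equal.
- Against it: A8 is harder to reach than 11. Boron on the methyl-bearing carbon needs either a branched-selective enantioselective hydroboration of the unactivated alkene in 9, which has weak precedent, or a homologation of a neopentyl-type boronic ester. NBS is also an electrophile for the chromene alkene and the dialkoxyarene. Three protecting groups must come off, one of them (the dioxolane) with acid.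
- Structure: equal at the carbinol.
- Mechanism: the alternative is the better on epimerisation, the worse on chemoselectivity towards the chromene.
- Step economy: longer, because of the protections and the access to A8.

Key step: step 5

Assumption: 1 (4'-hydroxy-2'-methoxyacetophenone) is a catalogue chemical; it already carries the acetyl group, so the chromene needs no separate acylation.
Remark: a diol-catalysed allylboration of 6 is not adopted, because BINOL-type diols exchange with acyclic or six-membered allylboronates but hardly with the commercial pinacol ester; step 3 uses commercial 7 under AgF–bisphosphine catalysis.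
Remark: the aryl iodide for step 9 must be the 5-iodo isomer 15; a 3-iodo isomer would give a wrongly fused benzofuran.
Remark: the carbinol oxygen goes through step 5 as the triethylsilyl ether; a free hydroxyl would become an aluminium alkoxide prone to ionisation and C-methylation at this electron-rich benzylic carbon, and a bulkier silyl group could not be removed from a tertiary centre without acid.

## Route

Step 1
Reactants: 1 1-(4-hydroxy-2-methoxyphenyl)ethan-1-one; 2 2-methylbut-3-yn-2-ol
Product: 4 1-{2-methoxy-4-[(2-methylbut-3-yn-2-yl)oxy]phenyl}ethan-1-one, via propargylic trifluoroacetate 3 (not isolated)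
Conditions: 2, (CF3CO)2O, DBU, MeCN, −5 °C; then 1, DBU, CuCl2·2H2O (0.1 mol %), 0 °C
Reagents that add atoms: none
Why: Copper-catalysed propargylic etherification: the tertiary trifluoroacetate 3 is ionised by copper to a propargyl/allenylidene electrophile that the phenoxide of 1 captures at the tertiary carbon. The para-acetyl group makes the phenol acidic enough for DBU, and the ketone is a spectator.

Step 2
Reactants: 4 1-{2-methoxy-4-[(2-methylbut-3-yn-2-yl)oxy]phenyl}ethan-1-one
Product: 6 1-(7-methoxy-2,2-dimethyl-2H-chromen-6-yl)ethan-1-one, via ortho-allenylphenol 5 (not isolated)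
Conditions: PhNEt2, 185 °C
Reagents that add atoms: none
Why: Aryl propargyl ether Claisen rearrangement: a [3,3] shift to the ortho carbon para to methoxy (the other ortho carbon is crowded between two oxygen substituents), tautomerisation to 5, 1,5-hydrogen shift and oxa-6π electrocyclisation close the pyran ring. The minor 5-methoxy regioisomer is expected to be removable by chromatography.

Step 3
Reactants: 6 1-(7-methoxy-2,2-dimethyl-2H-chromen-6-yl)ethan-1-one; 7 allyltrimethoxysilane
Product: 8 (2S)-2-(7-methoxy-2,2-dimethyl-2H-chromen-6-yl)pent-4-en-2-ol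
Conditions: AgF (5 mol %), (S)-DIFLUORPHOS (5 mol %), MeOH (1 equiv), THF, −78 → −40 °C; Et3N-deactivated silica
Reagents that add atoms: none
Why: Silver-catalysed asymmetric Sakurai–Hosomi allylation of a ketone: a bisphosphine–allylsilver species formed from 7 adds through a cyclic six-membered transition state to the Si face of the carbonyl, setting the (S)-carbinol, and methanol turns over the silver alkoxide. The ligand antipode is assigned by analogy with acetophenone-type ketones, where the (R)-ligand is expected to give Re-face addition; the sense is to be checked on the first run and the antipode exchanged if needed.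

Step 4
Reactants: 8 (2S)-2-(7-methoxy-2,2-dimethyl-2H-chromen-6-yl)pent-4-en-2-ol
Product: 9 triethyl{[(2S)-2-(7-methoxy-2,2-dimethyl-2H-chromen-6-yl)pent-4-en-2-yl]oxy}silane
Conditions: Et3SiOTf, 2,6-lutidine, CH2Cl2, −78 °C
Reagents that add atoms: triethylsilyl trifluoromethanesulfonate, CC[Si](CC)(CC)OS(=O)(=O)C(F)(F)F
Why: O-Silylation of a hindered tertiary alcohol with a silyl triflate and a non-nucleophilic base. Excess lutidine and low temperature keep the medium non-acidic so the benzylic C–O bond does not ionise; the stereocentre is not touched.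

Step 5
Reactants: 9 triethyl{[(2S)-2-(7-methoxy-2,2-dimethyl-2H-chromen-6-yl)pent-4-en-2-yl]oxy}silane
Product: 11 (2S,4S)-4-(7-methoxy-2,2-dimethyl-2H-chromen-6-yl)-2-methyl-4-[(triethylsilyl)oxy]pentan-1-ol, via primary dimethylalkylalane 10 (not isolated)
Conditions: Me3Al (3 equiv), (+)-bis(1-neomenthylindenyl)zirconium dichloride (5 mol %), methylaluminoxane (1 equiv), CH2Cl2, −20 → 0 °C; then dry O2, 0 °C; aq. Rochelle salt
Reagents that add atoms: trimethylaluminium, C[Al](C)C; dioxygen, O=O
Why: Zirconium-catalysed asymmetric carboalumination (ZACA reaction) of a terminal alkene carrying a remote silyl ether, a substrate class for which this reaction is established. Me3Al and methylaluminoxane turn the zirconocene dichloride into a cationic Zr–CH3 species; the terminal alkene of 9 coordinates and inserts in the 1,2-sense through a four-centre transition state, with methyl going to the internal carbon and zirconium to the terminal carbon. Alkyl exchange with Me3Al releases the primary alane 10 and regenerates Zr–CH3; dry O2 then inserts into the Al–C bonds and hydrolysis gives the primary alcohol. No ring is closed. The new methine centre is set by the chiral neomenthylindenyl ligand sphere (enantiomorphic-site control); the (+)-antipode is chosen because for alkenes of the type RCH2CH=CH2 it is the one expected to give the (S)-2-methylalkan-1-ol, and the carbinol centre one CH2 away should perturb this only slightly. The minor (2R,4S) diastereomer is to be removed by chromatography at this stage, which should also raise the enantiomeric purity of 11, because the mirror image of 11 can only arise from the minor enantiomer of 9 reacting against the catalyst preference. Chemoselectivity rests on the fact that only monosubstituted alkenes insert, so the cis-disubstituted, conjugated C3=C4 bond of the chromene is left alone. The benzylic C–O bond is shielded from the Lewis-acidic aluminium species by the hindered, weakly basic silyl ether oxygen and by the low temperature, and the non-acidic tartrate work-up spares the chromene.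

Step 6
Reactants: 11 (2S,4S)-4-(7-methoxy-2,2-dimethyl-2H-chromen-6-yl)-2-methyl-4-[(triethylsilyl)oxy]pentan-1-ol
Product: 12 (2S,4S)-4-(7-methoxy-2,2-dimethyl-2H-chromen-6-yl)-2-methyl-4-[(triethylsilyl)oxy]pentanal
Conditions: Dess–Martin periodinane, pyridine, CH2Cl2, 0 °C → rt
Reagents that add atoms: none
Why: Dess–Martin oxidation of a primary alcohol to the aldehyde. Pyridine buffers the acetic acid released, protecting the benzylic silyl ether and the chromene, and the non-enolising conditions should preserve the α-methyl stereocentre; the crude aldehyde is used at once.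

Step 7
Reactants: 12 (2S,4S)-4-(7-methoxy-2,2-dimethyl-2H-chromen-6-yl)-2-methyl-4-[(triethylsilyl)oxy]pentanal
Product: 13 triethyl{[(2S,4S)-2-(7-methoxy-2,2-dimethyl-2H-chromen-6-yl)-4-methylhex-5-yn-2-yl]oxy}silane
Conditions: dimethyl (1-diazo-2-oxopropyl)phosphonate, K2CO3, MeOH, 0 °C → rt
Reagents that add atoms: dimethyl (1-diazo-2-oxopropyl)phosphonate, COP(=O)(OC)C(=[N+]=[N-])C(C)=O
Why: Seyferth–Gilbert homologation in the Ohira–Bestmann variant: methanolysis of the reagent gives the diazomethylphosphonate anion, which olefinates the aldehyde; loss of N2 and a 1,2-hydrogen shift give the terminal alkyne, with the former aldehyde carbon as the internal sp carbon. A short reaction at low temperature limits enolisation of the α-branched aldehyde; the tertiary silyl ether is stable to methanolic carbonate.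

Step 8
Reactants: 14 1-(2,4-dihydroxyphenyl)ethan-1-one
Product: 15 1-(2,4-dihydroxy-5-iodophenyl)ethan-1-one
Conditions: BnMe3N+ ICl2−, NaHCO3, CH2Cl2/MeOH, rt
Reagents that add atoms: benzyltrimethylammonium dichloroiodate, C[N+](C)(C)Cc1ccccc1.Cl[I-]Cl
Why: Electrophilic aromatic iodination: C5 is ortho to the 4-hydroxyl, para to the 2-hydroxyl and less hindered than C3, and the bulky dichloroiodate under bicarbonate buffering should stop at mono-iodination. Any 3-iodo isomer is to be removed by crystallisation or chromatography.

Step 9
Reactants: 13 triethyl{[(2S,4S)-2-(7-methoxy-2,2-dimethyl-2H-chromen-6-yl)-4-methylhex-5-yn-2-yl]oxy}silane; 15 1-(2,4-dihydroxy-5-iodophenyl)ethan-1-one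
Product: 17 1-{6-hydroxy-2-[(2S,4S)-4-(7-methoxy-2,2-dimethyl-2H-chromen-6-yl)-4-[(triethylsilyl)oxy]pentan-2-yl]-1-benzofuran-5-yl}ethan-1-one, via ortho-alkynylphenol 16 (not isolated)
Conditions: PdCl2(PPh3)2 (3 mol %), CuI (6 mol %), Et3N, DMF (degassed), rt → 60 °C
Reagents that add atoms: none
Why: Sonogashira coupling (oxidative addition of the aryl iodide to zerovalent palladium, copper acetylide transmetalation, reductive elimination), followed in the same flask by 5-endo-dig heteroannulation of 16, in which the hydroxyl next to the alkyne adds to the metal-activated triple bond at the chain-bearing carbon. Only the former 4-hydroxyl is ortho to the alkyne, so the acetyl-chelated hydroxyl ends up at benzofuran C6. The propargylic methine carries no acidifying group and should keep its configuration under triethylamine.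

Step 10
Reactants: 17 1-{6-hydroxy-2-[(2S,4S)-4-(7-methoxy-2,2-dimethyl-2H-chromen-6-yl)-4-[(triethylsilyl)oxy]pentan-2-yl]-1-benzofuran-5-yl}ethan-1-one
Product: 18 1-{6-hydroxy-2-[(2S,4S)-4-hydroxy-4-(7-methoxy-2,2-dimethyl-2H-chromen-6-yl)pentan-2-yl]-1-benzofuran-5-yl}ethan-1-one
Conditions: Bu4NF (3 equiv), THF, 0 °C → rt; pH 7 phosphate buffer
Reagents that add atoms: none
Why: Fluoride-induced cleavage of the tertiary triethylsilyl ether. The basic medium and neutral buffered work-up avoid ionisation of the liberated tertiary benzylic alcohol and acid-induced reactions of the chromene; extra fluoride allows for the acidic phenol.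

## Compound list

1 | 1-(4-hydroxy-2-methoxyphenyl)ethan-1-one | COc1cc(O)ccc1C(C)=O | starting material
2 | 2-methylbut-3-yn-2-ol | CC(C)(O)C#C | starting material
3 | 2-methylbut-3-yn-2-yl trifluoroacetate | CC(C)(OC(=O)C(F)(F)F)C#C | intermediate (not isolated)
4 | 1-{2-methoxy-4-[(2-methylbut-3-yn-2-yl)oxy]phenyl}ethan-1-one | COc1cc(OC(C)(C)C#C)ccc1C(C)=O | intermediate
5 | 1-[4-hydroxy-2-methoxy-5-(3-methylbuta-1,2-dien-1-yl)phenyl]ethan-1-one | COc1cc(O)c(C=C=C(C)C)cc1C(C)=O | intermediate (not isolated)
6 | 1-(7-methoxy-2,2-dimethyl-2H-chromen-6-yl)ethan-1-one | COc1cc2c(cc1C(C)=O)C=CC(C)(C)O2 | intermediate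
7 | allyltrimethoxysilane | C=CC[Si](OC)(OC)OC | starting material
8 | (2S)-2-(7-methoxy-2,2-dimethyl-2H-chromen-6-yl)pent-4-en-2-ol | COc1cc2c(cc1[C@@](C)(O)CC=C)C=CC(C)(C)O2 | intermediate
9 | triethyl{[(2S)-2-(7-methoxy-2,2-dimethyl-2H-chromen-6-yl)pent-4-en-2-yl]oxy}silane | COc1cc2c(cc1[C@@](C)(O[Si](CC)(CC)CC)CC=C)C=CC(C)(C)O2 | intermediate
10 | dimethyl{(2S,4S)-4-(7-methoxy-2,2-dimethyl-2H-chromen-6-yl)-2-methyl-4-[(triethylsilyl)oxy]pentyl}alane | COc1cc2c(cc1[C@@](C)(O[Si](CC)(CC)CC)C[C@H](C)C[Al](C)C)C=CC(C)(C)O2 | intermediate (not isolated)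
11 | (2S,4S)-4-(7-methoxy-2,2-dimethyl-2H-chromen-6-yl)-2-methyl-4-[(triethylsilyl)oxy]pentan-1-ol | COc1cc2c(cc1[C@@](C)(O[Si](CC)(CC)CC)C[C@H](C)CO)C=CC(C)(C)O2 | intermediate
12 | (2S,4S)-4-(7-methoxy-2,2-dimethyl-2H-chromen-6-yl)-2-methyl-4-[(triethylsilyl)oxy]pentanal | COc1cc2c(cc1[C@@](C)(O[Si](CC)(CC)CC)C[C@H](C)C=O)C=CC(C)(C)O2 | intermediate
13 | triethyl{[(2S,4S)-2-(7-methoxy-2,2-dimethyl-2H-chromen-6-yl)-4-methylhex-5-yn-2-yl]oxy}silane | COc1cc2c(cc1[C@@](C)(O[Si](CC)(CC)CC)C[C@H](C)C#C)C=CC(C)(C)O2 | intermediate
14 | 1-(2,4-dihydroxyphenyl)ethan-1-one | CC(=O)c1ccc(O)cc1O | starting material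
15 | 1-(2,4-dihydroxy-5-iodophenyl)ethan-1-one | CC(=O)c1cc(I)c(O)cc1O | intermediate
16 | 1-{2,4-dihydroxy-5-[(3S,5S)-5-(7-methoxy-2,2-dimethyl-2H-chromen-6-yl)-3-methyl-5-[(triethylsilyl)oxy]hex-1-yn-1-yl]phenyl}ethan-1-one | COc1cc2c(cc1[C@@](C)(O[Si](CC)(CC)CC)C[C@H](C)C#Cc1cc(C(C)=O)c(O)cc1O)C=CC(C)(C)O2 | intermediate (not isolated)
17 | 1-{6-hydroxy-2-[(2S,4S)-4-(7-methoxy-2,2-dimethyl-2H-chromen-6-yl)-4-[(triethylsilyl)oxy]pentan-2-yl]-1-benzofuran-5-yl}ethan-1-one | COc1cc2c(cc1[C@@](C)(O[Si](CC)(CC)CC)C[C@H](C)c1cc3cc(C(C)=O)c(O)cc3o1)C=CC(C)(C)O2 | intermediate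
18 | 1-{6-hydroxy-2-[(2S,4S)-4-hydroxy-4-(7-methoxy-2,2-dimethyl-2H-chromen-6-yl)pentan-2-yl]-1-benzofuran-5-yl}ethan-1-one | COc1cc2c(cc1[C@@](C)(O)C[C@H](C)c1cc3cc(C(C)=O)c(O)cc3o1)C=CC(C)(C)O2 | target

## Step count and least certain steps

Total: 10 steps. Longest linear sequence: 9 steps (steps 1–7, 9 and 10); step 8 is a one-step side branch.

Step 5 (key step). The most likely failure is Lewis-acid ionisation of the benzylic C–O bond, followed by methyl transfer from aluminium or elimination to a styrene, because the cation would be stabilised by the ortho-methoxy and para-alkoxy groups. The second concern is only moderate face selectivity of methyl delivery, which would cost material at the diastereomer separation. The fallback sets out from 9 and comes back at 11; it replaces catalytic carbometalation by auxiliary-controlled enolate methylation: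
- Hydroboration of the terminal alkene with 9-BBN (THF, 0 °C → rt; NaOH, H2O2), which should leave the cis-disubstituted chromene alkene alone, gives (4S)-4-(7-methoxy-2,2-dimethyl-2H-chromen-6-yl)-4-[(triethylsilyl)oxy]pentan-1-ol F1.
- Oxidation with Pr4N[RuO4] (cat.) and N-methylmorpholine N-oxide hydrate in MeCN gives (4S)-4-(7-methoxy-2,2-dimethyl-2H-chromen-6-yl)-4-[(triethylsilyl)oxy]pentanoic acid F2.
- Coupling with (4S)-4-benzyl-1,3-oxazolidin-2-one (DCC, DMAP, CH2Cl2) gives (4S)-4-benzyl-3-{(4S)-4-(7-methoxy-2,2-dimethyl-2H-chromen-6-yl)-4-[(triethylsilyl)oxy]pentanoyl}-1,3-oxazolidin-2-one F3.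
- Enolisation with NaHMDS (THF, −78 °C) and methylation with MeI on the face away from the benzyl group gives (4S)-4-benzyl-3-{(2S,4S)-4-(7-methoxy-2,2-dimethyl-2H-chromen-6-yl)-2-methyl-4-[(triethylsilyl)oxy]pentanoyl}-1,3-oxazolidin-2-one F4.
- Reduction with LiBH4 (Et2O, MeOH, 0 °C) releases the auxiliary and gives 11.

Step 3. Poor face selectivity or low conversion may result, because the ortho-methoxy group twists and crowds the carbonyl and the two alkoxy groups deactivate it. The fallback sets out from 6 and comes back at 8; it sets the configuration by ketone reduction and transfers it stereospecifically: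
- Asymmetric transfer hydrogenation (RuCl[(R,R)-TsDPEN](p-cymene), HCO2Na, MeOH/H2O, 40 °C) gives (1R)-1-(7-methoxy-2,2-dimethyl-2H-chromen-6-yl)ethan-1-ol F5.
- Carbamoylation (iPr2NCOCl, Et3N, toluene, 90 °C) gives (1R)-1-(7-methoxy-2,2-dimethyl-2H-chromen-6-yl)ethyl N,N-di(propan-2-yl)carbamate F6.
- Deprotonation with s-BuLi (Et2O, −78 °C), trapping with allylboronic acid pinacol ester and 1,2-shift of the allyl group promoted by MgBr2/MeOH on warming give 2-[(2R)-2-(7-methoxy-2,2-dimethyl-2H-chromen-6-yl)pent-4-en-2-yl]-4,4,5,5-tetramethyl-1,3,2-dioxaborolane F7.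
- Oxidation (NaOH, H2O2, THF, 0 °C) with retention gives 8.

Step 2. The sigmatropic shift may go in part to the ortho carbon between the two oxygen substituents, giving the 5-methoxy isomer, because both ortho positions are electronically activated and only sterics separate them. The fallback sets out from 1 and comes back at 6; it fixes the ring position by electrophilic substitution:
- Iodination (BnMe3N+ ICl2−, NaHCO3, CH2Cl2/MeOH), ortho to hydroxyl and para to methoxy, gives 1-(4-hydroxy-5-iodo-2-methoxyphenyl)ethan-1-one F8.
- Mizoroki–Heck coupling with 2-methylbut-3-en-2-ol (Pd(OAc)2, P(o-tolyl)3, Et3N, MeCN, 80 °C) gives 1-{4-hydroxy-5-[(1E)-3-hydroxy-3-methylbut-1-en-1-yl]-2-methoxyphenyl}ethan-1-one F9.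
- Cyclodehydration (pyridinium p-toluenesulfonate, toluene, 80 °C) closes the pyran ring through the allylic cation and gives 6.

Step 7. Partial epimerisation of the methyl-bearing carbon may occur, because the aldehyde can enolise in methanolic carbonate before it is olefinated. The fallback sets out from 12 and comes back at 13; it keeps the aldehyde away from alkoxide base (Corey–Fuchs sequence):
- CBr4, PPh3 and Et3N in CH2Cl2 at 0 °C give {[(2S,4S)-6,6-dibromo-2-(7-methoxy-2,2-dimethyl-2H-chromen-6-yl)-4-methylhex-5-en-2-yl]oxy}triethylsilane F10.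
- n-BuLi (2.2 equiv, THF, −78 °C), then aq. NH4Cl, gives 13 by bromine–lithium exchange, rearrangement to the lithium acetylide and protonation.

## Further compounds

F1 | step 5 | (4S)-4-(7-methoxy-2,2-dimethyl-2H-chromen-6-yl)-4-[(triethylsilyl)oxy]pentan-1-ol | COc1cc2c(cc1[C@@](C)(O[Si](CC)(CC)CC)CCCO)C=CC(C)(C)O2
F2 | step 5 | (4S)-4-(7-methoxy-2,2-dimethyl-2H-chromen-6-yl)-4-[(triethylsilyl)oxy]pentanoic acid | COc1cc2c(cc1[C@@](C)(O[Si](CC)(CC)CC)CCC(O)=O)C=CC(C)(C)O2
F3 | step 5 | (4S)-4-benzyl-3-{(4S)-4-(7-methoxy-2,2-dimethyl-2H-chromen-6-yl)-4-[(triethylsilyl)oxy]pentanoyl}-1,3-oxazolidin-2-one | COc1cc2c(cc1[C@@](C)(O[Si](CC)(CC)CC)CCC(=O)N1[C@@H](Cc3ccccc3)COC1=O)C=CC(C)(C)O2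
F4 | step 5 | (4S)-4-benzyl-3-{(2S,4S)-4-(7-methoxy-2,2-dimethyl-2H-chromen-6-yl)-2-methyl-4-[(triethylsilyl)oxy]pentanoyl}-1,3-oxazolidin-2-one | COc1cc2c(cc1[C@@](C)(O[Si](CC)(CC)CC)C[C@H](C)C(=O)N1[C@@H](Cc3ccccc3)COC1=O)C=CC(C)(C)O2
F5 | step 3 | (1R)-1-(7-methoxy-2,2-dimethyl-2H-chromen-6-yl)ethan-1-ol | COc1cc2c(cc1[C@@H](C)O)C=CC(C)(C)O2
F6 | step 3 | (1R)-1-(7-methoxy-2,2-dimethyl-2H-chromen-6-yl)ethyl N,N-di(propan-2-yl)carbamate | COc1cc2c(cc1[C@@H](C)OC(=O)N(C(C)C)C(C)C)C=CC(C)(C)O2
F7 | step 3 | 2-[(2R)-2-(7-methoxy-2,2-dimethyl-2H-chromen-6-yl)pent-4-en-2-yl]-4,4,5,5-tetramethyl-1,3,2-dioxaborolane | COc1cc2c(cc1[C@@](C)(B1OC(C)(C)C(C)(C)O1)CC=C)C=CC(C)(C)O2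
F8 | step 2 | 1-(4-hydroxy-5-iodo-2-methoxyphenyl)ethan-1-one | COc1cc(O)c(I)cc1C(C)=O
F9 | step 2 | 1-{4-hydroxy-5-[(1E)-3-hydroxy-3-methylbut-1-en-1-yl]-2-methoxyphenyl}ethan-1-one | COc1cc(O)c(/C=C/C(C)(C)O)cc1C(C)=O
F10 | step 7 | {[(2S,4S)-6,6-dibromo-2-(7-methoxy-2,2-dimethyl-2H-chromen-6-yl)-4-methylhex-5-en-2-yl]oxy}triethylsilane | COc1cc2c(cc1[C@@](C)(O[Si](CC)(CC)CC)C[C@H](C)C=C(Br)Br)C=CC(C)(C)O2
A1 | alternative 1 | 1-{6-hydroxy-2-[(2S,4S)-4-(7-methoxy-2,2-dimethyl-2H-chromen-6-yl)-4-[(triethylsilyl)oxy]pentan-2-yl]-1-benzofuran-5-yl}ethan-1-one | COc1cc2c(cc1[C@@](C)(O[Si](CC)(CC)CC)C[C@H](C)c1cc3cc(C(C)=O)c(O)cc3o1)C=CC(C)(C)O2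
A2 | alternative 1 | {5-acetyl-4-hydroxy-2-[((2S,4S)-4-(7-methoxy-2,2-dimethyl-2H-chromen-6-yl)-2-methyl-4-[(triethylsilyl)oxy]pentanoyl)oxy]benzyl}(triphenyl)phosphonium bromide | COc1cc2c(cc1[C@@](C)(O[Si](CC)(CC)CC)C[C@H](C)C(=O)Oc1cc(O)c(C(C)=O)cc1C[P+](c1ccccc1)(c1ccccc1)c1ccccc1)C=CC(C)(C)O2.[Br-]
A3 | alternative 2 | (2S,4S)-2-(7-methoxy-2,2-dimethyl-2H-chromen-6-yl)-4-{5-(2-methyl-1,3-dioxolan-2-yl)-6-[(triisopropylsilyl)oxy]-1-benzofuran-2-yl}pentan-2-ol | COc1cc2c(cc1[C@@](C)(O)C[C@H](C)c1cc3cc(C4(C)OCCO4)c(O[Si](C(C)C)(C(C)C)C(C)C)cc3o1)C=CC(C)(C)O2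
A4 | alternative 2 | (1R)-1-(7-methoxy-2,2-dimethyl-2H-chromen-6-yl)ethyl N,N-di(propan-2-yl)carbamate | COc1cc2c(cc1[C@@H](C)OC(=O)N(C(C)C)C(C)C)C=CC(C)(C)O2
A5 | alternative 2 | 2-{(2S)-2-[5-(2-methyl-1,3-dioxolan-2-yl)-6-[(triisopropylsilyl)oxy]-1-benzofuran-2-yl]propyl}-4,4,5,5-tetramethyl-1,3,2-dioxaborolane | CC1(C)OB(C[C@H](C)c2cc3cc(C4(C)OCCO4)c(O[Si](C(C)C)(C(C)C)C(C)C)cc3o2)OC1(C)C
A6 | alternative 3 | triethyl{[(2S,4S)-2-(7-methoxy-2,2-dimethyl-2H-chromen-6-yl)-4-{5-(2-methyl-1,3-dioxolan-2-yl)-6-[(triisopropylsilyl)oxy]-1-benzofuran-2-yl}pentan-2-yl]oxy}silane | COc1cc2c(cc1[C@@](C)(O[Si](CC)(CC)CC)C[C@H](C)c1cc3cc(C4(C)OCCO4)c(O[Si](C(C)C)(C(C)C)C(C)C)cc3o1)C=CC(C)(C)O2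
A7 | alternative 3 | triisopropyl{[5-(2-methyl-1,3-dioxolan-2-yl)-1-benzofuran-6-yl]oxy}silane | CC1(OCCO1)c1cc2ccoc2cc1O[Si](C(C)C)(C(C)C)C(C)C
A8 | alternative 3 | triethyl{[(2S,4S)-2-(7-methoxy-2,2-dimethyl-2H-chromen-6-yl)-4-(4,4,5,5-tetramethyl-1,3,2-dioxaborolan-2-yl)pentan-2-yl]oxy}silane | COc1cc2c(cc1[C@@](C)(O[Si](CC)(CC)CC)C[C@H](C)B1OC(C)(C)C(C)(C)O1)C=CC(C)(C)O2
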